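**Plan**
- Retrosynthesis: the four C–Br bonds are cut first (C3–Br and C4–Br back to C–H, C2–Br and C5–Br back to C–CO2H), then N1–CH3, then the ring bond N1–C5, then the C2–C3 and C4–C5 bonds.
- Enabling feature: N1 and the carbon chain C2–C3–C4–C5 of the pyrrole are the atoms of a pyridazine ring short of one nitrogen. C2 and C5, which end up carrying bromine, are where two ester groups can sit to make that diazine reducible and later be exchanged for bromine by ipso-substitution.
- Forward order: the pyridazine ring arises first, by cycloaddition of a tetrazine diester with a two-carbon enol ether and loss of N2 and ethanol. The pyrrole ring arises second, by reductive contraction with loss of ammonia. N-methylation, saponification and four-fold bromination follow.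
- Stereochemistry: the target is planar and achiral with no stereocentre, so nothing has to be set or protected.

Key step: step 2

Remark: dimethyl 1,2,4,5-tetrazine-3,6-dicarboxylate 1 is assumed to be a purchased reagent; it is moisture-sensitive, so step 1 is run in dry solvent.

**Step 1**
Reactants: 1 dimethyl 1,2,4,5-tetrazine-3,6-dicarboxylate; 2 ethyl vinyl ether
Product: 5 dimethyl pyridazine-3,6-dicarboxylate, via tetraazabicyclooctadiene cycloadduct 3 (not isolated), via 4-ethoxy-4,5-dihydropyridazine diester 4 (not isolated)
Conditions: 2 (3 equiv), dry 1,4-dioxane, 25 °C (N2 evolution), then 60 °C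
Reagents that add atoms: none
Why: Inverse-electron-demand Diels–Alder (Carboni–Lindsey) reaction in which the low LUMO of the doubly ester-substituted tetrazine meets the HOMO of the enol ether, cycloadduct 3 ejects N2 by retro-[4+2], and dihydrodiazine 4 (after tautomerisation to its 1,4-dihydro form) loses ethanol to reach the aromatic pyridazine, regiochemistry being moot for the symmetrical diene.

**Step 2**
Reactants: 5 dimethyl pyridazine-3,6-dicarboxylate
Product: 9 dimethyl 1H-pyrrole-2,5-dicarboxylate, via 1,4-dihydropyridazine diester 6 (not isolated), via ring-opened amino imine 7 (not isolated), via 2-amino-2,3-dihydropyrrole diester 8 (not isolated)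
Conditions: Zn dust (10 equiv), AcOH, 25 °C, 12–24 h
Reagents that add atoms: none
Why: Zinc in acetic acid passes two electrons and two protons to the ester-activated diazine 5 to give the 1,4-dihydropyridazine 6, and a second two-electron transfer breaks its weak N–N bond to give the Z-enamine/imine 7, whose nitrogens sit on C2 and C5 of the six-carbon chain. The enamine nitrogen then adds to the protonated imine carbon in a 5-exo-trig closure that makes the N1–C5 bond of the pyrrole (aminal 8), and loss of ammonia from 8 aromatises the ring to 9. The closest known reaction type is the reductive ring contraction of electron-poor 1,2-diazines to pyrroles with zinc in acetic acid. No stereocentre results, because the only sp3 ring carbon of the sequence (C2 of 8) is erased on aromatisation. The selectivity needed is chemoselectivity: reduction has to end at N–N scission and leave the esters, the enamine C=C bond and the product untouched. The two ester groups at C3 and C6 secure this by making the diazine and its dihydro form the most easily reduced functions present, and the fast, irreversible loss of ammonia removes the reducible imine as soon as the ring has closed.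

**Step 3**
Reactants: 9 dimethyl 1H-pyrrole-2,5-dicarboxylate; 10 iodomethane
Product: 11 dimethyl 1-methyl-1H-pyrrole-2,5-dicarboxylate
Conditions: MeI (1.5 equiv), K2CO3 (2 equiv), DMF, rt
Reagents that add atoms: iodomethane 10, CI
Why: N-Alkylation of a pyrrolide by SN2, since the NH flanked by two ester groups is acidic enough for K2CO3 in DMF and, with both α-carbons blocked and the β-carbons deactivated, the anion reacts with iodomethane at nitrogen.

**Step 4**
Reactants: 11 dimethyl 1-methyl-1H-pyrrole-2,5-dicarboxylate
Product: 13 1-methyl-1H-pyrrole-2,5-dicarboxylic acid, via disodium dicarboxylate 12 (not isolated)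
Conditions: NaOH (4 equiv), MeOH/H2O, reflux; then 2 M HCl, 0 °C, pH 2
Reagents that add atoms: sodium hydroxide, [Na+].[OH-]
Why: Saponification (base-mediated acyl–oxygen ester hydrolysis) of both methyl esters gives the dicarboxylate 12, and cold acidification should release the diacid without the heat that would invite protodecarboxylation.

**Step 5**
Reactants: 13 1-methyl-1H-pyrrole-2,5-dicarboxylic acid
Product: 17 2,3,4,5-tetrabromo-1-methyl-1H-pyrrole, via 5-bromo-1-methylpyrrole-2-carboxylic acid 14 (not isolated), via 2,5-dibromo-1-methylpyrrole 15 (not isolated), via 2,3,5-tribromo-1-methylpyrrole 16 (not isolated)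
Conditions: NBS (4.2 equiv), NaHCO3 (2.2 equiv, buffer), DMF, 0 °C to rt, dark
Reagents that add atoms: N-bromosuccinimide, O=C1CCC(=O)N1Br
Why: Electrophilic aromatic substitution with NBS, in which ipso-attack at the carboxylate-bearing α-carbons C2 and C5 is followed by loss of CO2 (bromodecarboxylation, a standard reaction of pyrrole-2-carboxylic acids) and C3 and C4 undergo ordinary C–H bromination; each lost carboxyl group leaves a more electron-rich ring, so the sequence should run through to the tetrabromide, and the order shown for 14–16 is the most probable one but does not affect the product.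

**Compound list**
1 | dimethyl 1,2,4,5-tetrazine-3,6-dicarboxylate | COC(=O)c1nnc(nn1)C(=O)OC | starting material
2 | ethyl vinyl ether | C=COCC | starting material
3 | dimethyl 7-ethoxy-2,3,5,6-tetraazabicyclo[2.2.2]octa-2,5-diene-1,4-dicarboxylate (racemic) | COC(=O)C12N=NC(N=N1)(C(=O)OC)C(OCC)C2 | intermediate (not isolated)
4 | dimethyl 4-ethoxy-4,5-dihydropyridazine-3,6-dicarboxylate (racemic) | COC(=O)C1=NN=C(C(=O)OC)C(OCC)C1 | intermediate (not isolated)
5 | dimethyl pyridazine-3,6-dicarboxylate | COC(=O)c1ccc(nn1)C(=O)OC | intermediate
6 | dimethyl 1,4-dihydropyridazine-3,6-dicarboxylate | COC(=O)C1=NNC(=CC1)C(=O)OC | intermediate (not isolated)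
7 | dimethyl (2Z)-2-amino-5-iminohex-2-enedioate | COC(=O)/C(N)=C/CC(=N)C(=O)OC | intermediate (not isolated)
8 | dimethyl 2-amino-2,3-dihydro-1H-pyrrole-2,5-dicarboxylate (racemic) | COC(=O)C1=CCC(N)(N1)C(=O)OC | intermediate (not isolated)
9 | dimethyl 1H-pyrrole-2,5-dicarboxylate | COC(=O)c1ccc([nH]1)C(=O)OC | intermediate
10 | iodomethane | CI | starting material
11 | dimethyl 1-methyl-1H-pyrrole-2,5-dicarboxylate | COC(=O)c1ccc(n1C)C(=O)OC | intermediate
12 | disodium 1-methyl-1H-pyrrole-2,5-dicarboxylate | Cn1c(C(=O)[O-])ccc1C(=O)[O-].[Na+].[Na+] | intermediate (not isolated)
13 | 1-methyl-1H-pyrrole-2,5-dicarboxylic acid | Cn1c(C(=O)O)ccc1C(=O)O | intermediate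
14 | 5-bromo-1-methyl-1H-pyrrole-2-carboxylic acid (present as its sodium carboxylate) | Cn1c(Br)ccc1C(=O)O | intermediate (not isolated)
15 | 2,5-dibromo-1-methyl-1H-pyrrole | Cn1c(Br)ccc1Br | intermediate (not isolated)
16 | 2,3,5-tribromo-1-methyl-1H-pyrrole | Cn1c(Br)cc(Br)c1Br | intermediate (not isolated)
17 | 2,3,4,5-tetrabromo-1-methyl-1H-pyrrole | Cn1c(Br)c(Br)c(Br)c1Br | target

**Step count**
Total steps: 5. Longest linear sequence: 5 steps (1 → 5 → 9 → 11 → 13 → 17).

**Steps most likely to fail**

Step 5. The one-flask sequence may suffer from oxidative degradation of the electron-rich bromopyrroles by surplus electrophilic bromine, or from incomplete ipso-substitution at the carboxyl-bearing carbons. The fallback separates the two tasks. It sets out from diacid 13: thermal protodecarboxylation (Cu powder, quinoline, about 200 °C, product distilled out as it forms) would give 1-methyl-1H-pyrrole F1. F1 would then be brominated at all four free ring positions with NBS (4 equiv) in THF from −78 °C to rt, a standard way to perbrominated N-alkylpyrroles. This comes back to the route at target 17.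

Step 2. The reduction may run past N–N scission, saturating the enamine or imine before closure, or it may stall at the dihydrodiazine stage. The fallback replaces the dissolving metal by a cathode, which meters the electrons. It sets out from pyridazine 5: controlled-potential electrolysis in a divided cell (glassy-carbon cathode, aqueous acetate buffer/MeCN) would be held first at the first two-electron wave to reach 6. It would then be held at the more negative second wave for N–N scission, below the potential at which the esters or the pyrrole are reduced. Closure and loss of ammonia proceed in the cell through 7 and 8, and the fallback comes back to the route at pyrrole 9. No compound outside the list arises (entry F0).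

Step 1. The tetrazine may be destroyed by adventitious nucleophiles before cycloaddition, or loss of ethanol may be sluggish and leave a mixture of dihydrodiazine tautomers. The fallback uses an alkene that needs no elimination and enters the key step one oxidation level lower. It sets out from tetrazine 1: cycloaddition with ethene (balloon, dry 1,4-dioxane, rt) would give dimethyl 2,3,5,6-tetraazabicyclo[2.2.2]octa-2,5-diene-1,4-dicarboxylate F2. F2 loses N2 to give dimethyl 4,5-dihydropyridazine-3,6-dicarboxylate F3, which tautomerises to the conjugated 1,4-dihydropyridazine. The fallback comes back to the route at 6, the first in-flask intermediate of step 2, which is then exposed to Zn/AcOH so that only N–N scission, closure and loss of ammonia remain.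

**Further compounds**
F1 | step 5 | 1-methyl-1H-pyrrole | Cn1cccc1
F0 | step 2 | none | none
F2 | step 1 | dimethyl 2,3,5,6-tetraazabicyclo[2.2.2]octa-2,5-diene-1,4-dicarboxylate | COC(=O)C12CCC(N=N1)(N=N2)C(=O)OC
F3 | step 1 | dimethyl 4,5-dihydropyridazine-3,6-dicarboxylate | COC(=O)C1=NN=C(CC1)C(=O)OC
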